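**Retrosynthetic overview**
1. Feature: the ring oxygen O1 of ring C is bound to C8a of ring A, and C8a lies para to the C6 hydroxyl. An oxidised C6 phenol is therefore electrophilic at C8a, so the C8a-O1 bond can be made directly from C8a-H.
2. First disconnection (ring C, the only ring to be built): C8a-O1. This gives an open 1,3-diketone with free C6-OH, 5-OMe, 7-OMe, C8a-H and a tosylated ring B.
3. Second disconnection: C2-C3. This gives a ring A methyl ketone (from 2,6-dimethoxyphenol) and a ring B acid chloride (from 2,5-dimethoxyphenol).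
4. Rings A and B are bought. Ring C is closed anodically, then the 5-methyl ether and the tosylate are removed.

Key step: step 9

Remark: flavone numbering (O1, C2 to C8a, primed numbers for ring B) is also used for the open-chain precursors, and phenols 1 and 5 are taken as commercial.

**Step 1**
Reactants: 1 2,6-dimethoxyphenol
Product: 2 2,6-dimethoxyphenyl methanesulfonate
Conditions: MsCl, Et3N, CH2Cl2, 0 °C
Reagents that add atoms: methanesulfonyl chloride, CS(=O)(=O)Cl
Why: O-Sulfonylation of a phenol turns the strongest donor of the ring into a weak acceptor that is stable to Lewis acids, so only the two methoxy groups direct the next step.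

**Step 2**
Reactants: 2 2,6-dimethoxyphenyl methanesulfonate
Product: 3 3-acetyl-2,6-dimethoxyphenyl methanesulfonate
Conditions: AcCl, SnCl4, CH2Cl2, 0 °C to rt
Reagents that add atoms: acetyl chloride, CC(=O)Cl
Why: Friedel-Crafts acylation should go to C3 (equivalent to C5 by symmetry) because that carbon is para to one methoxy group and ortho to the other while C4 is meta to both, and SnCl4 is mild enough to spare the methyl ether next to the new ketone.

**Step 3**
Reactants: 3 3-acetyl-2,6-dimethoxyphenyl methanesulfonate
Product: 4 1-(3-hydroxy-2,4-dimethoxyphenyl)ethanone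
Conditions: NaOH (2 M aq), 1,4-dioxane, 70 °C; then 1 M HCl
Reagents that add atoms: none
Why: Alkaline hydrolysis of an aryl sulfonate with S-O cleavage is run without an alcohol so that no alkylating sulfonate ester can form, and the methyl ketone and both methyl ethers are inert to it.

**Step 4**
Reactants: 5 2,5-dimethoxyphenol
Product: 7 4-hydroxy-2,5-dimethoxybenzaldehyde, via iminium chloride 6 (not isolated)
Conditions: POCl3, DMF, 0 °C to rt; then ice-water
Reagents that add atoms: N,N-dimethylformamide, CN(C)C=O; water, O
Why: Vilsmeier-Haack formylation should attack C4, which is para to the hydroxyl and ortho to the 5-OMe, because C6 is wedged between two oxygen substituents and C3 is activated by one methoxy group only, and any O-formate is lost in the aqueous hydrolysis.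

**Step 5**
Reactants: 7 4-hydroxy-2,5-dimethoxybenzaldehyde
Product: 8 4-formyl-2,5-dimethoxyphenyl 4-methylbenzenesulfonate
Conditions: TsCl, Et3N, DMAP (cat.), CH2Cl2, 0 °C to rt
Reagents that add atoms: 4-methylbenzenesulfonyl chloride, Cc1ccc(S(=O)(=O)Cl)cc1
Why: O-Sulfonylation of an acidic para-formylphenol installs a group that resists oxidants, amide bases, BCl3 and the anode, and that lowers the electron density of ring B.

**Step 6**
Reactants: 8 4-formyl-2,5-dimethoxyphenyl 4-methylbenzenesulfonate
Product: 9 2,5-dimethoxy-4-(tosyloxy)benzoic acid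
Conditions: NaClO2, NaH2PO4, 2-methyl-2-butene, t-BuOH-H2O, rt
Reagents that add atoms: sodium chlorite, [Na+].[O-]Cl=O
Why: Pinnick oxidation converts the aldehyde into the acid without the Dakin-type cleavage that peroxy oxidants cause on alkoxybenzaldehydes, and the alkene scavenges hypochlorous acid before it can chlorinate the ring.

**Step 7**
Reactants: 9 2,5-dimethoxy-4-(tosyloxy)benzoic acid
Product: 10 2,5-dimethoxy-4-(tosyloxy)benzoyl chloride
Conditions: (COCl)2, DMF (cat.), CH2Cl2, 0 °C to rt; evaporation, used crude
Reagents that add atoms: oxalyl chloride, ClC(=O)C(=O)Cl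
Why: DMF-catalysed acid chloride formation gives only gaseous by-products and yields an acyl donor that releases no alkoxide, which could attack the tosylate in the next step.

**Step 8**
Reactants: 4 1-(3-hydroxy-2,4-dimethoxyphenyl)ethanone; 10 2,5-dimethoxy-4-(tosyloxy)benzoyl chloride
Product: 12 4-[3-(3-hydroxy-2,4-dimethoxyphenyl)-3-oxopropanoyl]-2,5-dimethoxyphenyl 4-methylbenzenesulfonate, via dilithium dianion 11 (not isolated)
Conditions: 4, LiHMDS (3.3 equiv), THF, -78 to -10 °C; then 10 (1.0 equiv), -78 °C to rt; then 1 M HCl
Reagents that add atoms: none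
Why: This is the C-acylation of a lithium polyanion of a hydroxyacetophenone with an aroyl chloride (a crossed Claisen-type acylation), in which the enolate carbon far outruns the phenoxide shielded by two ortho methoxy groups and the third equivalent of base takes up the acidic diketone as it forms.

**Step 9**
Reactants: 12 4-[3-(3-hydroxy-2,4-dimethoxyphenyl)-3-oxopropanoyl]-2,5-dimethoxyphenyl 4-methylbenzenesulfonate
Product: 15 4-(6-hydroxy-5,7-dimethoxy-4-oxo-4H-chromen-2-yl)-2,5-dimethoxyphenyl 4-methylbenzenesulfonate, via phenoxonium cation 13 (not isolated), via 8aH-dienone 14 (not isolated)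
Conditions: reticulated vitreous carbon anode, Pt cathode, undivided cell, Bu4NPF6 (0.1 M), HFIP-CH2Cl2 (4:1), 5 mM in 12, constant current (about 1 mA cm-2), 2.0 to 2.2 F mol-1, rt, Ar
Reagents that add atoms: none
Why: Proposed new method: the C6 hydroxyl of ring A is the only free phenol and the most electron-rich site of 12, so the carbon anode should remove two electrons and the phenolic proton to give phenoxonium cation 13, which HFIP stabilises without adding to it and whose charge is shared by C5, C7 and C8a. The oxygen on C2 of the enolised diketone then bonds to C8a, para to the C6 oxygen, to give dienone 14, and loss of the C8a proton restores ring A while the Pt cathode converts the released protons into H2. Ring C closes as a six-membered ring (O1, C2, C3, C4, C4a, C8a) by capture of a trigonal cationic carbon, 6-exo-trig when counted on the C8=C8a bond of the quinoid cation, and no stereocentre remains because the sp3 C8a of racemic 14 becomes planar again. The nearest known reaction types are the anodic methoxylation of phenols to quinone monoketals, the anodic C-H lactonisation of biaryl-2-carboxylic acids to benzocoumarins and the chemical oxidative cyclisation of 2,3'-dihydroxybenzophenones to 2-hydroxyxanthones, but the enol oxygen of a 1,3-diketone has not been used in this role. Chemoselective oxidation of ring A is required and is secured by the sulfonate and acyl groups on ring B, which lift the potential of its 1,4-dimethoxyarene unit well above that of the phenol. Site selectivity is also required: C3 could reach C8a or C5 only through a four-membered ring, closure of the enol oxygen on C5 gives a mixed ketal that cannot aromatise and should reopen by ionisation in HFIP, high dilution holds back radical dimerisation at C8a, and stopping near 2 F mol-1 protects 15, whose new para oxygen is only a weak donor because it belongs to a vinylogous ester.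

**Step 10**
Reactants: 15 4-(6-hydroxy-5,7-dimethoxy-4-oxo-4H-chromen-2-yl)-2,5-dimethoxyphenyl 4-methylbenzenesulfonate
Product: 17 4-(5,6-dihydroxy-7-methoxy-4-oxo-4H-chromen-2-yl)-2,5-dimethoxyphenyl 4-methylbenzenesulfonate, via cyclic chloroboronate 16 (not isolated)
Conditions: BCl3 (2.5 equiv), CH2Cl2, -78 to 0 °C; then 1 M HCl, rt
Reagents that add atoms: none
Why: This is the known chelation-directed 5-O-demethylation of flavones, in which the 5-OMe is wedged between the C4 carbonyl and the boron-bound O6, is twisted out of conjugation and is the most basic ether oxygen, whereas the 7-OMe is conjugated with C4=O, the ring B ethers lack a chelating neighbour and the tosylate is inert to BCl3.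

**Step 11**
Reactants: 17 4-(5,6-dihydroxy-7-methoxy-4-oxo-4H-chromen-2-yl)-2,5-dimethoxyphenyl 4-methylbenzenesulfonate
Product: 18 5,6-dihydroxy-2-(4-hydroxy-2,5-dimethoxyphenyl)-7-methoxy-4H-chromen-4-one (5,6,4'-trihydroxy-7,2',5'-trimethoxyflavone, the target)
Conditions: KOH (2 M aq, degassed), 1,4-dioxane, 60 °C, Ar; then cold 1 M HCl
Reagents that add atoms: none
Why: Alkaline hydrolysis of an aryl tosylate by hydroxide attack at sulfur is helped by the electron-poor chromone para to the leaving phenoxide, oxygen is excluded because the 5,6-catecholate oxidises easily, and the polyanionic flavone should resist ring opening at this temperature.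

**Compound list**
1 | 2,6-dimethoxyphenol | COc1cccc(OC)c1O | starting material
2 | 2,6-dimethoxyphenyl methanesulfonate | COc1cccc(OC)c1OS(C)(=O)=O | intermediate
3 | 3-acetyl-2,6-dimethoxyphenyl methanesulfonate | COc1ccc(C(C)=O)c(OC)c1OS(C)(=O)=O | intermediate
4 | 1-(3-hydroxy-2,4-dimethoxyphenyl)ethanone | COc1ccc(C(C)=O)c(OC)c1O | intermediate
5 | 2,5-dimethoxyphenol | COc1ccc(OC)c(O)c1 | starting material
6 | N-(4-hydroxy-2,5-dimethoxybenzylidene)-N-methylmethanaminium chloride (not isolated) | COc1cc(C=[N+](C)C)c(OC)cc1O.[Cl-] | intermediate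
7 | 4-hydroxy-2,5-dimethoxybenzaldehyde | COc1cc(C=O)c(OC)cc1O | intermediate
8 | 4-formyl-2,5-dimethoxyphenyl 4-methylbenzenesulfonate | COc1cc(C=O)c(OC)cc1OS(=O)(=O)c1ccc(C)cc1 | intermediate
9 | 2,5-dimethoxy-4-(tosyloxy)benzoic acid | COc1cc(C(=O)O)c(OC)cc1OS(=O)(=O)c1ccc(C)cc1 | intermediate
10 | 2,5-dimethoxy-4-(tosyloxy)benzoyl chloride | COc1cc(C(=O)Cl)c(OC)cc1OS(=O)(=O)c1ccc(C)cc1 | intermediate
11 | dilithium phenoxide-enolate of 4 (not isolated) | COc1ccc(C(=C)[O-])c(OC)c1[O-].[Li+].[Li+] | intermediate
12 | 4-[3-(3-hydroxy-2,4-dimethoxyphenyl)-3-oxopropanoyl]-2,5-dimethoxyphenyl 4-methylbenzenesulfonate | COc1ccc(C(=O)CC(=O)c2cc(OC)c(OS(=O)(=O)c3ccc(C)cc3)cc2OC)c(OC)c1O | intermediate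
13 | ring A phenoxonium cation of the enol form of 12, charge drawn on C8a (not isolated) | COC1=C[CH+]C(C(=O)C=C(O)c2cc(OC)c(OS(=O)(=O)c3ccc(C)cc3)cc2OC)=C(OC)C1=O | intermediate
14 | 4-(5,7-dimethoxy-4,6-dioxo-6,8a-dihydro-4H-chromen-2-yl)-2,5-dimethoxyphenyl 4-methylbenzenesulfonate, racemic at C8a (not isolated) | COC1=CC2OC(=CC(=O)C2=C(OC)C1=O)c1cc(OC)c(OS(=O)(=O)c2ccc(C)cc2)cc1OC | intermediate
15 | 4-(6-hydroxy-5,7-dimethoxy-4-oxo-4H-chromen-2-yl)-2,5-dimethoxyphenyl 4-methylbenzenesulfonate | COc1cc2oc(-c3cc(OC)c(OS(=O)(=O)c4ccc(C)cc4)cc3OC)cc(=O)c2c(OC)c1O | intermediate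
16 | cyclic chloroboronate of 17, B-Cl bridging O5 and O6 (not isolated) | COc1cc2oc(-c3cc(OC)c(OS(=O)(=O)c4ccc(C)cc4)cc3OC)cc(=O)c2c2OB(Cl)Oc12 | intermediate
17 | 4-(5,6-dihydroxy-7-methoxy-4-oxo-4H-chromen-2-yl)-2,5-dimethoxyphenyl 4-methylbenzenesulfonate | COc1cc2oc(-c3cc(OC)c(OS(=O)(=O)c4ccc(C)cc4)cc3OC)cc(=O)c2c(O)c1O | intermediate
18 | 5,6-dihydroxy-2-(4-hydroxy-2,5-dimethoxyphenyl)-7-methoxy-4H-chromen-4-one | COc1cc(-c2cc(=O)c3c(O)c(O)c(OC)cc3o2)c(OC)cc1O | target

**Step count**
Total step count: 11.
Longest linear sequence: 8 steps (5 to 18, steps 4 to 11). The ring A branch from 1 runs over 7 steps.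

**Steps most likely to fail**

**Step 9 (Proposed new method).**
- What may go wrong:
  - The phenoxyl radical may couple intermolecularly at C8a before the second electron is removed.
  - Closure at the methoxy-bearing C5 may drain material through loss of methanol on work-up.
  - The product may be oxidised further once it accumulates.
- Fallback: known chemistry that installs the C8a oxygen before ring closure, setting out from 4 and coming back at 15.
  - Elbs persulfate oxidation of 4 (K2S2O8, aq KOH, rt) hydroxylates para to the free phenol through potassium 2-acetyl-4-hydroxy-3,5-dimethoxyphenyl sulfate F1.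
  - Warm dilute HCl hydrolyses F1 to 1-(3,6-dihydroxy-2,4-dimethoxyphenyl)ethanone F2.
  - F2 is treated with LiHMDS (5 equiv, THF, -78 °C) and then with 10. This gives 4-[3-(3,6-dihydroxy-2,4-dimethoxyphenyl)-3-oxopropanoyl]-2,5-dimethoxyphenyl 4-methylbenzenesulfonate F3.
  - Acid-catalysed cyclodehydration of F3 (H2SO4 cat., AcOH, 95 °C) closes ring C through the ortho hydroxyl and gives 15.

**Step 8.**
- What may go wrong:
  - O-acylation of the phenoxide may compete with C-acylation.
  - A second acylation of the diketonate may occur.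
  - The excess amide base may slowly attack the sulfonate.
- Fallback: the phenol is masked so that only a mono-enolate and two equivalents of base are needed, setting out from 4 and coming back at 12.
  - Benzylation of 4 (BnBr, K2CO3, DMF, rt) gives 1-[3-(benzyloxy)-2,4-dimethoxyphenyl]ethanone F4.
  - The lithium enolate of F4 (LiHMDS, 2.2 equiv, THF, -78 °C) is acylated with 10. This gives 4-{3-[3-(benzyloxy)-2,4-dimethoxyphenyl]-3-oxopropanoyl}-2,5-dimethoxyphenyl 4-methylbenzenesulfonate F5.
  - Hydrogenolysis of F5 (H2, 1 atm, Pd/C, EtOAc) frees the C6 phenol without touching the aryl tosylate or the diketone and gives 12.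

**Step 11.**
- What may go wrong:
  - Traces of air may oxidise the 5,6-catecholate.
  - Hydroxide may open ring C during prolonged heating.
- Fallback: the two deprotections are inverted so that the base never meets a catechol and the last operation is acidic, setting out from 15 and coming back at 18.
  - Hydrolysis of the tosylate of 15 (KOH aq, 1,4-dioxane, 60 °C, Ar) gives 6-hydroxy-2-(4-hydroxy-2,5-dimethoxyphenyl)-5,7-dimethoxy-4H-chromen-4-one F6.
  - BCl3 (3.5 equiv, CH2Cl2, -78 to 0 °C, then 1 M HCl) removes the chelated 5-methyl group of F6 and gives 18.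

**Further compounds**
F1 | step 9 | potassium 2-acetyl-4-hydroxy-3,5-dimethoxyphenyl sulfate | COc1cc(OS(=O)(=O)[O-])c(C(C)=O)c(OC)c1O.[K+]
F2 | step 9 | 1-(3,6-dihydroxy-2,4-dimethoxyphenyl)ethanone | COc1cc(O)c(C(C)=O)c(OC)c1O
F3 | step 9 | 4-[3-(3,6-dihydroxy-2,4-dimethoxyphenyl)-3-oxopropanoyl]-2,5-dimethoxyphenyl 4-methylbenzenesulfonate | COc1cc(O)c(C(=O)CC(=O)c2cc(OC)c(OS(=O)(=O)c3ccc(C)cc3)cc2OC)c(OC)c1O
F4 | step 8 | 1-[3-(benzyloxy)-2,4-dimethoxyphenyl]ethanone | COc1ccc(C(C)=O)c(OC)c1OCc1ccccc1
F5 | step 8 | 4-{3-[3-(benzyloxy)-2,4-dimethoxyphenyl]-3-oxopropanoyl}-2,5-dimethoxyphenyl 4-methylbenzenesulfonate | COc1ccc(C(=O)CC(=O)c2cc(OC)c(OS(=O)(=O)c3ccc(C)cc3)cc2OC)c(OC)c1OCc1ccccc1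
F6 | step 11 | 6-hydroxy-2-(4-hydroxy-2,5-dimethoxyphenyl)-5,7-dimethoxy-4H-chromen-4-one | COc1cc(-c2cc(=O)c3c(OC)c(O)c(OC)cc3o2)c(OC)cc1O
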